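**Retrosynthetic overview**

1. Target 26 comes from dehydration of the C12 carbinol 25 (forms C11=C12). 25 comes from the C12 aldehyde 23 and 3-bromofuran-2(5H)-one. The C19 acetate and 3-OH derive from an axial C4 nitrile and a C3 ketone, and C8=CH2 from a C8 ketone (16).
2. Diketone 16 comes from the acyclic cyclopropanol enone 14 in one redox-neutral radical cascade. The C8 cyclopropanol opens to a C6 radical, which closes ring B (C5–C6) onto the (E)-C5=C10 alkene. The tertiary C10 radical then closes ring A by forming C1–C10 onto the C1=C2–C3=O enone.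
3. Enabling feature: the methyl-bearing quaternary C10 at the ring A/ring B fusion sits between an oxygenated C3 in ring A and the sp2 C8 in ring B. Both can be ketones, so C3 activates C1 as radical acceptor and C8 (as cyclopropanol) releases the C6 radical. The quaternary C4 (CH3, C19 as C≡N) next to C5 steers the fold.
4. Precursor 14 comes from aldehyde 6 (β-methyl-γ-butyrolactone: alkylation, Kulinkovich) and cyanoacetyl oxazolidinone 9, through Knoevenagel condensation, auxiliary-controlled deconjugative methylation (sets C4 and the (E)-alkene), Weinreb amide and vinyl ketone.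
5. Ring order: ring B, then ring A, both in step 10. Before that step the only ring is the cyclopropane that is consumed.

Key step: step 10

Remark: lactone 1 is used as the racemate, because its two stereocentres become C10 (made planar in step 7) and C9 (equilibrated in step 10). Compounds 3–6 are therefore racemic (one enantiomer drawn) and 10–15 are C9-epimeric mixtures with C9 (and C10 while sp3) left open in the SMILES. Locants C1–C20 in names of 15–26 are the ent-labdane positions of the target.

**Step 1**
Reactants: 1 (±)-4-methyldihydrofuran-2(3H)-one; 2 tert-butyl(2-iodoethoxy)dimethylsilane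
Product: 3 (3R*,4R*)-3-[2-(tert-butyldimethylsilyloxy)ethyl]-4-methyldihydrofuran-2(3H)-one (trans, racemic)
Conditions: LiN(iPr)2, THF, −78 °C; then 2, DMPU, −78 to −20 °C
Reagents that add atoms: none
Why: Kinetic lactone enolate alkylation (SN2) with the primary iodide should occur anti to the 4-methyl group and give the trans lactone, whose two centres are inconsequential later.

**Step 2**
Reactants: 3
Product: 4 1-[(3R*,4R*)-1-(tert-butyldimethylsilyloxy)-5-hydroxy-4-methylpentan-3-yl]cyclopropan-1-ol
Conditions: Ti(OiPr)4 (0.3 equiv), EtMgBr (3 equiv), THF/Et2O, 0 °C to rt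
Reagents that add atoms: ethylmagnesium bromide, CC[Mg]Br
Why: The Kulinkovich reaction (titanacyclopropane from EtMgBr and Ti(OiPr)4) should convert the lactone carbonyl into the 1-substituted cyclopropanol (future C6–C8) and free the primary alcohol, while the silyl ether is inert.

**Step 3**
Reactants: 4
Product: 5 (3R*,4R*)-1-(tert-butyldimethylsilyloxy)-4-methyl-5-(trimethylsilyloxy)-3-[1-(trimethylsilyloxy)cyclopropyl]pentane
Conditions: Me3SiCl, imidazole, DMF, 0 °C to rt
Reagents that add atoms: chlorotrimethylsilane, C[Si](C)(C)Cl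
Why: Silylation of both hydroxyl groups masks the cyclopropanol, which would otherwise add to the alkylidene unit made in step 6 (oxa-Michael).

**Step 4**
Reactants: 5
Product: 6 (2R*,3R*)-5-(tert-butyldimethylsilyloxy)-2-methyl-3-[1-(trimethylsilyloxy)cyclopropyl]pentanal
Conditions: (COCl)2, DMSO, CH2Cl2, −78 to −30 °C; Et3N, −78 °C to rt
Reagents that add atoms: none
Why: Swern oxidation should cleave and oxidise the unhindered primary trimethylsilyl ether directly to the aldehyde, leaving the tertiary cyclopropyl silyl ether and the TBS ether untouched.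

**Step 5**
Reactants: 7 (R)-4-benzyloxazolidin-2-one; 8 cyanoacetic acid
Product: 9 3-[(4R)-4-benzyl-2-oxooxazolidin-3-yl]-3-oxopropanenitrile
Conditions: t-BuCOCl, Et3N, THF, −20 °C; then 7, LiCl, rt
Reagents that add atoms: none
Why: N-Acylation of the oxazolidinone through the pivaloyl mixed anhydride gives the chiral cyanoacetyl donor without touching its stereocentre.

**Step 6**
Reactants: 6; 9
Product: 10 (4R)-4-benzyl-3-{7-(tert-butyldimethylsilyloxy)-2-cyano-4-methyl-5-[1-(trimethylsilyloxy)cyclopropyl]hept-2-enoyl}oxazolidin-2-one (alkene isomers, C4/C5 of the chain in both configurations)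
Conditions: piperidine (cat.), AcOH (cat.), 4 Å MS, CH2Cl2, rt
Reagents that add atoms: none
Why: Knoevenagel condensation of the doubly activated methylene with the α-branched aldehyde forms the C4=C5 bond; alkene geometry and the C10 configuration are irrelevant because both are lost in step 7.

**Step 7**
Reactants: 10
Product: 11 (4R)-4-benzyl-3-{(2R,3E)-7-(tert-butyldimethylsilyloxy)-2-cyano-2,4-dimethyl-5-[1-(trimethylsilyloxy)cyclopropyl]hept-3-enoyl}oxazolidin-2-one (both C5 epimers of the chain)
Conditions: NaN(SiMe3)2, THF, −78 °C; MeI, −78 to −30 °C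
Reagents that add atoms: iodomethane, CI
Why: Deconjugative α-alkylation under Evans auxiliary control: γ-deprotonation at C10 gives the chelated sodium dienolate with the small nitrile cis to nitrogen, MeI should attack C4 on the face away from the benzyl group to set C4 as R, and the branched C9 substituent turns away from C4 to give the (E)-C5=C10 alkene.

**Step 8**
Reactants: 11
Product: 12 (2R,3E)-7-(tert-butyldimethylsilyloxy)-2-cyano-N-methoxy-N,2,4-trimethyl-5-[1-(trimethylsilyloxy)cyclopropyl]hept-3-enamide (both C5 epimers)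
Conditions: Me(MeO)NH·HCl, AlMe3, CH2Cl2, 0 °C to rt
Reagents that add atoms: N,O-dimethylhydroxylamine hydrochloride, CNOC.Cl
Why: Aluminium amide transamidation at the activated exocyclic acyl group releases the auxiliary and gives the Weinreb amide without touching the quaternary C4.

**Step 9**
Reactants: 12
Product: 14 (4R,5E)-9-(tert-butyldimethylsilyloxy)-7-(1-hydroxycyclopropyl)-4,6-dimethyl-3-oxonona-1,5-diene-4-carbonitrile (both C7 epimers), via silyl ether 13 (not isolated)
Conditions: CH2=CHMgBr, THF, −78 to −20 °C; then 1 M aq. HCl, THF, 0 °C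
Reagents that add atoms: vinylmagnesium bromide, C=C[Mg]Br
Why: Weinreb ketone synthesis installs the C1=C2–C3=O acceptor through the stable chelated tetrahedral intermediate, and the dilute acid work-up should remove only the labile tertiary trimethylsilyl ether.

**Step 10**
Reactants: 14
Product: 16 12-(tert-butyldimethylsilyloxy)-3,8-dioxo-13,14,15,16,17-pentanor-ent-labdan-19-nitrile (trans-decalin; C4 nitrile axial and cis to CH3-20, 4-CH3 equatorial, H-5 trans to CH3-20, C9 chain equatorial), via crude C9-epimeric diketone 15 (not isolated)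
Conditions: [Ir(dF(CF3)ppy)2(5,5′-d(CF3)bpy)]PF6 (2 mol %), 2,4,6-collidine (1 equiv), degassed PhCF3, 2 mM, blue LEDs, rt; then DBU (0.3 equiv), CH2Cl2, rt
Reagents that add atoms: none
Why: Proposed new method: excited trivalent iridium and collidine should oxidise the cyclopropanol O–H by proton-coupled electron transfer, β-scission gives the primary β-keto radical at C6, this closes ring B by 6-endo-trig addition to C5 of the C5=C10 alkene, the tertiary C10 radical closes ring A by 6-endo-trig Giese addition to C1 of the vinyl ketone (the C1–C10 bond), and the electrophilic C2 radical is reduced by divalent iridium and protonated by collidinium, so the step is a redox-neutral isomerisation. The closest known reaction types are the photocatalytic ring-opening/Giese alkylation of cyclopropanols and the 6-endo radical polyene cyclisations (acyl-radical or metal-hydride initiated) that give trans-decalins with an angular methyl group. C5 is set in the first closure by the C4 stereocentre: allylic 1,3-strain with the C10 methyl places the small linear nitrile inside, the acyl arm anti to the incoming radical and the methyl outside. C10 is set in the second closure through a chair transition state with the nitrile axial, which gives the trans fusion, and C9 is set afterwards by DBU equilibration next to the C8 ketone, so both C9 epimers of 14 converge. The step needs 6-endo over 5-exo closure (5-exo would have to bond to the fully substituted C10), face selectivity at C5, and survival of the alkyl radicals until they cyclise; these are secured by the C10 methyl, the nitrile/acyl pattern on C4, high dilution and the absence of any hydrogen-atom donor.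

**Step 11**
Reactants: 16
Product: 17 12-(tert-butyldimethylsilyloxy)-3-hydroxy-8-oxo-13,14,15,16,17-pentanor-ent-labdan-19-nitrile (3-OH equatorial, cis to the nitrile)
Conditions: NaBH4 (0.5 equiv), CH2Cl2/MeOH, −40 °C
Reagents that add atoms: none
Why: Hydride reduction should select the α-cyano-activated C3 ketone, whose axial trajectory is open, over the C8 ketone, whose axial trajectory is blocked by the syn-axial C10 methyl, and axial attack gives the equatorial 3-alcohol.

**Step 12**
Reactants: 17
Product: 18 12-(tert-butyldimethylsilyloxy)-3-hydroxy-13,14,15,16-tetranor-ent-labd-8(17)-en-19-nitrile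
Conditions: Zn, CH2Br2, TiCl4, THF/CH2Cl2, 0 °C to rt
Reagents that add atoms: dibromomethane, BrCBr
Why: Takai–Lombardo methylenation is non-basic, so it should convert the hindered C8 ketone into the exocyclic alkene without epimerising C9 and without retro-aldol cleavage of the β-hydroxy nitrile.

**Step 13**
Reactants: 18
Product: 20 12-(tert-butyldimethylsilyloxy)-13,14,15,16-tetranor-ent-labd-8(17)-ene-3,19-diol, via hydroxy aldehyde 19 (not isolated)
Conditions: iBu2AlH (4 equiv), toluene, −78 to −20 °C; aq. tartaric acid, rt; then NaBH4, MeOH, 0 °C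
Reagents that add atoms: water, O
Why: Partial reduction of the axial nitrile stops at the N-aluminio imine, hydrolysis gives the C19 aldehyde, and borohydride reduces it to the C19 alcohol before retro-aldol can occur.

**Step 14**
Reactants: 20
Product: 21 19-acetoxy-12-(tert-butyldimethylsilyloxy)-13,14,15,16-tetranor-ent-labd-8(17)-en-3-ol
Conditions: Ac2O (1.1 equiv), pyridine, CH2Cl2, 0 °C
Reagents that add atoms: acetic anhydride, CC(=O)OC(C)=O
Why: Selective acylation of the primary C19 hydroxyl over the secondary 3-hydroxyl beside the quaternary C4 installs the acetate of the target.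

**Step 15**
Reactants: 21
Product: 22 19-acetoxy-13,14,15,16-tetranor-ent-labd-8(17)-ene-3,12-diol
Conditions: HF·pyridine, THF/pyridine, 0 °C to rt
Reagents that add atoms: none
Why: Buffered fluoride desilylation frees the C12 alcohol under conditions that leave the acetate and the exocyclic alkene intact.

**Step 16**
Reactants: 22
Product: 23 19-acetoxy-3-hydroxy-13,14,15,16-tetranor-ent-labd-8(17)-en-12-al
Conditions: TEMPO (10 mol %), PhI(OAc)2, CH2Cl2, rt
Reagents that add atoms: none
Why: Oxoammonium (TEMPO) oxidation is selective for the unhindered primary C12 alcohol over the hindered secondary 3-hydroxyl.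

**Step 17**
Reactants: 23; 24 3-bromofuran-2(5H)-one
Product: 25 19-acetoxy-3,12-dihydroxy-ent-labda-8(17),13-dien-16,15-olide (both C12 epimers)
Conditions: CrCl2 (4 equiv), NiCl2 (2 mol %), DMF, rt
Reagents that add atoms: none
Why: Nozaki–Hiyama–Kishi coupling of the alkenyl bromide with the aldehyde forms the C12–C13 bond under neutral conditions that tolerate the free 3-hydroxyl and the acetate; the C12 configuration is lost in step 18.

**Step 18**
Reactants: 25
Product: 26 19-O-acetyl-14-deoxy-11,12-didehydroandrographolide (target; C3 R, C4 R, C5 S, C9 R, C10 R, 11E)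
Conditions: neutral Al2O3, pyridine, reflux
Reagents that add atoms: none
Why: Dehydration of the allylic C12 alcohol, whose only β-hydrogens are on C11, should give the conjugated (E)-dienyl butenolide; the hindered 3-hydroxyl is unaffected.

**Compound list**

1 | (±)-4-methyldihydrofuran-2(3H)-one (β-methyl-γ-butyrolactone) | CC1COC(=O)C1 | starting material
2 | tert-butyl(2-iodoethoxy)dimethylsilane | CC(C)(C)[Si](C)(C)OCCI | starting material
3 | (3R*,4R*)-3-[2-(tert-butyldimethylsilyloxy)ethyl]-4-methyldihydrofuran-2(3H)-one (racemic, one enantiomer drawn) | C[C@H]1COC(=O)[C@@H]1CCO[Si](C)(C)C(C)(C)C | intermediate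
4 | 1-[(3R*,4R*)-1-(tert-butyldimethylsilyloxy)-5-hydroxy-4-methylpentan-3-yl]cyclopropan-1-ol (racemic) | C[C@@H](CO)[C@@H](CCO[Si](C)(C)C(C)(C)C)C1(O)CC1 | intermediate
5 | (3R*,4R*)-1-(tert-butyldimethylsilyloxy)-4-methyl-5-(trimethylsilyloxy)-3-[1-(trimethylsilyloxy)cyclopropyl]pentane (racemic) | C[C@@H](CO[Si](C)(C)C)[C@@H](CCO[Si](C)(C)C(C)(C)C)C1(O[Si](C)(C)C)CC1 | intermediate
6 | (2R*,3R*)-5-(tert-butyldimethylsilyloxy)-2-methyl-3-[1-(trimethylsilyloxy)cyclopropyl]pentanal (racemic) | C[C@@H](C=O)[C@@H](CCO[Si](C)(C)C(C)(C)C)C1(O[Si](C)(C)C)CC1 | intermediate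
7 | (R)-4-benzyloxazolidin-2-one | O=C1OC[C@@H](Cc2ccccc2)N1 | starting material
8 | cyanoacetic acid | N#CCC(=O)O | starting material
9 | 3-[(4R)-4-benzyl-2-oxooxazolidin-3-yl]-3-oxopropanenitrile | N#CCC(=O)N1C(=O)OC[C@H]1Cc1ccccc1 | intermediate
10 | (4R)-4-benzyl-3-{7-(tert-butyldimethylsilyloxy)-2-cyano-4-methyl-5-[1-(trimethylsilyloxy)cyclopropyl]hept-2-enoyl}oxazolidin-2-one (isomer mixture) | CC(C=C(C#N)C(=O)N1C(=O)OC[C@H]1Cc1ccccc1)C(CCO[Si](C)(C)C(C)(C)C)C1(O[Si](C)(C)C)CC1 | intermediate
11 | (4R)-4-benzyl-3-{(2R,3E)-7-(tert-butyldimethylsilyloxy)-2-cyano-2,4-dimethyl-5-[1-(trimethylsilyloxy)cyclopropyl]hept-3-enoyl}oxazolidin-2-one (C5 epimers) | C/C(=C\[C@](C)(C#N)C(=O)N1C(=O)OC[C@H]1Cc1ccccc1)C(CCO[Si](C)(C)C(C)(C)C)C1(O[Si](C)(C)C)CC1 | intermediate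
12 | (2R,3E)-7-(tert-butyldimethylsilyloxy)-2-cyano-N-methoxy-N,2,4-trimethyl-5-[1-(trimethylsilyloxy)cyclopropyl]hept-3-enamide (C5 epimers) | C/C(=C\[C@](C)(C#N)C(=O)N(C)OC)C(CCO[Si](C)(C)C(C)(C)C)C1(O[Si](C)(C)C)CC1 | intermediate
13 | (4R,5E)-9-(tert-butyldimethylsilyloxy)-4,6-dimethyl-3-oxo-7-[1-(trimethylsilyloxy)cyclopropyl]nona-1,5-diene-4-carbonitrile (C7 epimers; not isolated) | C/C(=C\[C@](C)(C#N)C(=O)C=C)C(CCO[Si](C)(C)C(C)(C)C)C1(O[Si](C)(C)C)CC1 | intermediate
14 | (4R,5E)-9-(tert-butyldimethylsilyloxy)-7-(1-hydroxycyclopropyl)-4,6-dimethyl-3-oxonona-1,5-diene-4-carbonitrile (C7 epimers) | C/C(=C\[C@](C)(C#N)C(=O)C=C)C(CCO[Si](C)(C)C(C)(C)C)C1(O)CC1 | intermediate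
15 | 12-(tert-butyldimethylsilyloxy)-3,8-dioxo-13,14,15,16,17-pentanor-ent-labdan-19-nitrile, both C9 epimers (not isolated) | O=C1CC[C@@H]2[C@](C)(C#N)C(=O)CC[C@@]2(C)C1CCO[Si](C)(C)C(C)(C)C | intermediate
16 | 12-(tert-butyldimethylsilyloxy)-3,8-dioxo-13,14,15,16,17-pentanor-ent-labdan-19-nitrile (C9 chain equatorial) | O=C1CC[C@@H]2[C@](C)(C#N)C(=O)CC[C@@]2(C)[C@@H]1CCO[Si](C)(C)C(C)(C)C | intermediate
17 | 12-(tert-butyldimethylsilyloxy)-3-hydroxy-8-oxo-13,14,15,16,17-pentanor-ent-labdan-19-nitrile (3-OH equatorial) | O=C1CC[C@@H]2[C@](C)(C#N)[C@H](O)CC[C@@]2(C)[C@@H]1CCO[Si](C)(C)C(C)(C)C | intermediate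
18 | 12-(tert-butyldimethylsilyloxy)-3-hydroxy-13,14,15,16-tetranor-ent-labd-8(17)-en-19-nitrile | C=C1CC[C@@H]2[C@](C)(C#N)[C@H](O)CC[C@@]2(C)[C@@H]1CCO[Si](C)(C)C(C)(C)C | intermediate
19 | 12-(tert-butyldimethylsilyloxy)-3-hydroxy-13,14,15,16-tetranor-ent-labd-8(17)-en-19-al (not isolated) | C=C1CC[C@@H]2[C@](C)(C=O)[C@H](O)CC[C@@]2(C)[C@@H]1CCO[Si](C)(C)C(C)(C)C | intermediate
20 | 12-(tert-butyldimethylsilyloxy)-13,14,15,16-tetranor-ent-labd-8(17)-ene-3,19-diol | C=C1CC[C@@H]2[C@](C)(CO)[C@H](O)CC[C@@]2(C)[C@@H]1CCO[Si](C)(C)C(C)(C)C | intermediate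
21 | 19-acetoxy-12-(tert-butyldimethylsilyloxy)-13,14,15,16-tetranor-ent-labd-8(17)-en-3-ol | C=C1CC[C@@H]2[C@](C)(COC(C)=O)[C@H](O)CC[C@@]2(C)[C@@H]1CCO[Si](C)(C)C(C)(C)C | intermediate
22 | 19-acetoxy-13,14,15,16-tetranor-ent-labd-8(17)-ene-3,12-diol | C=C1CC[C@@H]2[C@](C)(COC(C)=O)[C@H](O)CC[C@@]2(C)[C@@H]1CCO | intermediate
23 | 19-acetoxy-3-hydroxy-13,14,15,16-tetranor-ent-labd-8(17)-en-12-al | C=C1CC[C@@H]2[C@](C)(COC(C)=O)[C@H](O)CC[C@@]2(C)[C@@H]1CC=O | intermediate
24 | 3-bromofuran-2(5H)-one | O=C1OCC=C1Br | starting material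
25 | 19-acetoxy-3,12-dihydroxy-ent-labda-8(17),13-dien-16,15-olide (C12 epimers) | C=C1CC[C@@H]2[C@](C)(COC(C)=O)[C@H](O)CC[C@@]2(C)[C@@H]1CC(O)C1=CCOC1=O | intermediate
26 | 19-O-acetyl-14-deoxy-11,12-didehydroandrographolide | C=C1CC[C@@H]2[C@](C)(COC(C)=O)[C@H](O)CC[C@@]2(C)[C@@H]1/C=C/C1=CCOC1=O | target

**Step count and risks**

Total step count: 18. Longest linear sequence: 17 steps (steps 1–4 and 6–18; step 5 is a one-step side branch).

Steps most likely to fail:

1. Step 10 (Proposed new method). The first ring closure must bond C6 to C5 beside the quaternary C4. It may lose out to 5-exo closure at C10, to a 1,5-hydrogen shift from C11, or to intermolecular addition to the vinyl ketone. The vinyl ketone may also be consumed by light or base, and the attack on C5 may not be fully face-selective. The fallback uses known chemistry and sets out from 14. Electrophilic ring opening of the cyclopropanol with N-bromosuccinimide (CH2Cl2, −78 °C) should give the β-bromo ketone (4R,5E)-7-(3-bromopropanoyl)-9-(tert-butyldimethylsilyloxy)-4,6-dimethyl-3-oxonona-1,5-diene-4-carbonitrile F1. Slow addition of Bu3SnH with AIBN (benzene, 80 °C, 2 mM) then runs the two 6-endo closures as a conventional reductive tin-hydride radical chain, without photocatalyst, base or light. DBU equilibration at C9 brings the material back to 16.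

2. Step 7. Facial control may erode because the cyano-stabilised sodium dienolate chelates weakly; the new C5=C10 alkene may form as an E/Z mixture, or methylation may occur at the γ-carbon. The fallback replaces auxiliary control by catalyst control and sets out from 6. Knoevenagel condensation with methyl cyanoacetate should give methyl 7-(tert-butyldimethylsilyloxy)-2-cyano-4-methyl-5-[1-(trimethylsilyloxy)cyclopropyl]hept-2-enoate F2. Deconjugative methylation under asymmetric phase-transfer catalysis (C2-symmetric N-spiro binaphthyl quaternary ammonium bromide, MeI, CsOH·H2O, toluene, −40 °C) should give methyl (2R,3E)-7-(tert-butyldimethylsilyloxy)-2-cyano-2,4-dimethyl-5-[1-(trimethylsilyloxy)cyclopropyl]hept-3-enoate F3 by ion-pair control. Treatment with i-PrMgCl and Me(MeO)NH·HCl converts the ester into 12.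

3. Step 11. Hydride may fail to distinguish the two carbonyl groups (reducing both) or may attack C3 from the equatorial side. The fallback differentiates the ketones by protection and sets out from 16. Triflate-catalysed ketalisation with 1,2-bis(trimethylsilyloxy)ethane (Me3SiOTf cat., CH2Cl2, −78 °C) should protect only the unactivated C8 ketone as the 8,8-ethylenedioxy-3-oxo nitrile F4, because the α-cyano C3 ketone resists oxocarbenium formation. NaBH4 then gives the 8,8-ethylenedioxy-3-hydroxy nitrile F5. PPTS in wet acetone removes the dioxolane and returns 17.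

**Further compounds**

F1 | step 10 | (4R,5E)-7-(3-bromopropanoyl)-9-(tert-butyldimethylsilyloxy)-4,6-dimethyl-3-oxonona-1,5-diene-4-carbonitrile (C7 epimers) | C/C(=C\[C@](C)(C#N)C(=O)C=C)C(CCO[Si](C)(C)C(C)(C)C)C(=O)CCBr
F2 | step 7 | methyl 7-(tert-butyldimethylsilyloxy)-2-cyano-4-methyl-5-[1-(trimethylsilyloxy)cyclopropyl]hept-2-enoate (isomer mixture) | COC(=O)C(C#N)=CC(C)C(CCO[Si](C)(C)C(C)(C)C)C1(O[Si](C)(C)C)CC1
F3 | step 7 | methyl (2R,3E)-7-(tert-butyldimethylsilyloxy)-2-cyano-2,4-dimethyl-5-[1-(trimethylsilyloxy)cyclopropyl]hept-3-enoate (C5 epimers) | C/C(=C\[C@](C)(C#N)C(=O)OC)C(CCO[Si](C)(C)C(C)(C)C)C1(O[Si](C)(C)C)CC1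
F4 | step 11 | 12-(tert-butyldimethylsilyloxy)-8,8-ethylenedioxy-3-oxo-13,14,15,16,17-pentanor-ent-labdan-19-nitrile | C12(OCCO1)CC[C@@H]3[C@](C)(C#N)C(=O)CC[C@@]3(C)[C@@H]2CCO[Si](C)(C)C(C)(C)C
F5 | step 11 | 12-(tert-butyldimethylsilyloxy)-8,8-ethylenedioxy-3-hydroxy-13,14,15,16,17-pentanor-ent-labdan-19-nitrile | C12(OCCO1)CC[C@@H]3[C@](C)(C#N)[C@H](O)CC[C@@]3(C)[C@@H]2CCO[Si](C)(C)C(C)(C)C
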